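The plan cuts the C4–C5 bond of the dihydropyran ring (O1, C2 to C6). Two CH2 groups hang on C3: ring member C4 and the exocyclic carbon that bears the acetate. They differ only through ring membership, so C3 owes its chirality to the ring closure itself. An open-chain precursor with two equal CH2I groups therefore has C2 as its single stereocentre. This precursor is the benzofuran-2-ylacetic ester of an (R)-aryl carbinol carrying a CH(CH2I)2 unit. Deprotonation next to the benzofuran and attack on one CH2I group makes C4–C5, closes the δ-lactone and sets C3 trans to the C2 aryl group at once. The untouched CH2I group later takes up acetate.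

Key step: step 17

Remark: the labels O1 and C2 to C6 are those of the dihydropyran ring of the target and are used for all intermediates; the target SMILES is read as 2R,3S, with aryl and acetoxymethyl groups trans.

**Fragment A (steps 1 to 7)**

Step 1
Reactants: 1 vanillin (4-hydroxy-3-methoxybenzaldehyde)
Product: 2 3-methoxy-4-(triisopropylsilyloxy)benzaldehyde
Conditions: i-Pr3SiCl, imidazole, DMF, rt
Reagents that add atoms: triisopropylsilyl chloride, CC(C)[Si](Cl)(C(C)C)C(C)C
Why: Imidazole-promoted O-silylation of the only hydroxyl group, with the bulky triisopropylsilyl group chosen because it has to outlast acetate in DMF at step 21 and still leave with fluoride at the end.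

Step 2
Reactants: 3 (R)-4-benzyl-1,3-oxazolidin-2-one; 4 (E)-but-2-enoyl chloride
Product: 6 (R)-4-benzyl-3-[(E)-but-2-enoyl]-1,3-oxazolidin-2-one, via lithium oxazolidinonide 5 (not isolated)
Conditions: n-BuLi, THF, −78 °C; then 4, −78 to 0 °C
Reagents that add atoms: none
Why: N-Acylation of the lithiated oxazolidinone with an acid chloride is the standard way to load the auxiliary and does not touch its stereocentre.

Step 3
Reactants: 6 (R)-4-benzyl-3-[(E)-but-2-enoyl]-1,3-oxazolidin-2-one; 2 3-methoxy-4-(triisopropylsilyloxy)benzaldehyde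
Product: 9 (R)-4-benzyl-3-[(2R)-2-{(R)-hydroxy[3-methoxy-4-(triisopropylsilyloxy)phenyl]methyl}but-3-enoyl]-1,3-oxazolidin-2-one (syn aldol), via boron dienolate 7 (not isolated), via boron aldolate 8 (not isolated)
Conditions: Bu2BOTf, Et3N, CH2Cl2, −78 to 0 °C; then 2, −78 to 0 °C; then pH 7 buffer, MeOH, H2O2, 0 °C
Reagents that add atoms: none
Why: Evans syn aldol reaction of a deconjugated boron dienolate, in which soft enolisation removes a γ-proton, the Z-dienolate adds through its α-carbon in a closed chair-like transition state, and the benzyl group of the (R)-auxiliary shields one face so that the carbinol carbon (future C2) should form R, the α-centre being erased again at step 5.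

Step 4
Reactants: 9 syn aldol adduct
Product: 10 (1R,2S)-2-ethenyl-1-[3-methoxy-4-(triisopropylsilyloxy)phenyl]propane-1,3-diol
Conditions: LiBH4, THF, 0 °C to rt
Reagents that add atoms: none
Why: Reductive removal of the auxiliary (borohydride reduction of an N-acyloxazolidinone) turns the acyl carbon into the first hydroxymethyl arm without touching the vinyl group, the silyl ether or the carbinol centre.

Step 5
Reactants: 10 vinyl diol
Product: 12 (1R)-2-(hydroxymethyl)-1-[3-methoxy-4-(triisopropylsilyloxy)phenyl]propane-1,3-diol, via secondary ozonide 11 (not isolated)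
Conditions: O3, CH2Cl2, −78 °C (dye end point); then NaBH4, MeOH, −78 to 0 °C
Reagents that add atoms: ozone, [O-][O+]=O
Why: Ozonolysis with reductive borohydride work-up shortens the vinyl group to the second hydroxymethyl arm, so that C3 now carries two identical arms and ceases to be a stereocentre while C2 stays R, the terminal alkene being consumed before the arene when ozone is dosed to an indicator end point.

Step 6
Reactants: 12 triol
Product: 13 (R)-2-{hydroxy[3-methoxy-4-(triisopropylsilyloxy)phenyl]methyl}propane-1,3-diyl bis(4-methylbenzenesulfonate)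
Conditions: TsCl (2.1 equiv), pyridine, CH2Cl2, 0 °C
Reagents that add atoms: 4-toluenesulfonyl chloride, Cc1ccc(cc1)S(=O)(=O)Cl
Why: Chemoselective sulfonylation, in which tosyl chloride distinguishes on steric grounds between the two open primary hydroxyl groups and the secondary benzylic one flanked by an aryl ring and a branched carbon, so the carbinol stays free without any protecting group.

Step 7
Reactants: 13 bis-tosylate
Product: 14 (1R)-3-iodo-2-(iodomethyl)-1-[3-methoxy-4-(triisopropylsilyloxy)phenyl]propan-1-ol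
Conditions: NaI, acetone, reflux, dark
Reagents that add atoms: sodium iodide, [Na+].[I-]
Why: Finkelstein reaction at two primary carbons, driven by precipitation of sodium tosylate under neutral conditions, which puts both iodides in place before the fragments are joined so that no diol deprotection is ever needed beside the acid-labile ketal.

**Fragment B (steps 8 to 15)**

Step 8
Reactants: 15 2-bromo-1,4-dimethoxybenzene
Product: 16 1-(4-bromo-2,5-dimethoxyphenyl)ethanone
Conditions: AcCl, AlCl3, CH2Cl2, 0 °C to rt
Reagents that add atoms: acetyl chloride, CC(=O)Cl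
Why: Friedel–Crafts acylation should go ortho to a methoxy group and para to bromine, the position favoured by both substituents and free of steric crowding.

Step 9
Reactants: 16 1-(4-bromo-2,5-dimethoxyphenyl)ethanone
Product: 17 1-(4-bromo-2,5-dihydroxyphenyl)ethanone
Conditions: BBr3 (3 equiv), CH2Cl2, −78 °C to rt; then H2O
Reagents that add atoms: none
Why: Lewis acid cleavage of aryl methyl ethers with BBr3 removes both methyl groups, while ketone and aryl bromide are inert to it.

Step 10
Reactants: 18 but-3-yn-1-ol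
Product: 19 but-3-yn-1-yl acetate
Conditions: Ac2O, Et3N, DMAP (cat.), CH2Cl2, 0 °C to rt
Reagents that add atoms: acetic anhydride, CC(=O)OC(C)=O
Why: DMAP-catalysed O-acetylation masks the alcohol so that only the phenol is silylated at step 12.

Step 11
Reactants: 17 1-(4-bromo-2,5-dihydroxyphenyl)ethanone; 19 but-3-yn-1-yl acetate
Product: 21 2-(6-acetyl-5-hydroxy-1-benzofuran-2-yl)ethyl acetate, via alkynylphenol 20 (not isolated)
Conditions: PdCl2(PPh3)2 (cat.), CuI (cat.), Et3N, degassed DMF, 80 °C
Reagents that add atoms: none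
Why: Domino Sonogashira coupling and 5-endo-dig heteroannulation, in which the para acetyl group helps oxidative addition and only the hydroxyl group ortho to the alkyne can close the furan ring, so the hydrogen-bonded phenol next to the acetyl group stays free.

Step 12
Reactants: 21 2-(6-acetyl-5-hydroxy-1-benzofuran-2-yl)ethyl acetate
Product: 22 2-[6-acetyl-5-(triisopropylsilyloxy)-1-benzofuran-2-yl]ethyl acetate
Conditions: i-Pr3SiOTf, 2,6-lutidine, CH2Cl2, 0 °C to rt
Reagents that add atoms: triisopropylsilyl triflate, CC(C)[Si](OS(=O)(=O)C(F)(F)F)(C(C)C)C(C)C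
Why: O-Silylation with the silyl triflate is used because the phenol is hydrogen-bonded to the ketone and would react sluggishly with the chloride, and the acetate is unaffected.

Step 13
Reactants: 22 2-[6-acetyl-5-(triisopropylsilyloxy)-1-benzofuran-2-yl]ethyl acetate
Product: 23 2-[6-(2-methyl-1,3-dioxolan-2-yl)-5-(triisopropylsilyloxy)-1-benzofuran-2-yl]ethyl acetate
Conditions: Me3SiOCH2CH2OSiMe3, Me3SiOTf (cat.), CH2Cl2, −78 to 0 °C; pyridine quench
Reagents that add atoms: 1,2-bis(trimethylsilyloxy)ethane, C[Si](C)(C)OCCO[Si](C)(C)C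
Why: Noyori ketalisation is aprotic and is pulled forward by formation of hexamethyldisiloxane, so the ketone that would be enolised at step 17 and reduced at step 18 is masked without loss of silyl ether or acetate.

Step 14
Reactants: 23 ketal acetate
Product: 24 2-[6-(2-methyl-1,3-dioxolan-2-yl)-5-(triisopropylsilyloxy)-1-benzofuran-2-yl]ethanol
Conditions: K2CO3 (cat.), MeOH, 0 °C
Reagents that add atoms: none
Why: Base-catalysed transesterification (Zemplén-type methanolysis) frees the primary alcohol, while the hindered aryl silyl ether and the ketal tolerate cold carbonate in methanol.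

Step 15
Reactants: 24 ketal alcohol
Product: 26 [6-(2-methyl-1,3-dioxolan-2-yl)-5-(triisopropylsilyloxy)-1-benzofuran-2-yl]acetic acid, via arylacetaldehyde 25 (not isolated)
Conditions: TEMPO (cat.), NaClO2, NaOCl (cat.), MeCN–NaH2PO4/Na2HPO4 buffer (pH 6.7), 35 °C; cold work-up at pH 4 to 5
Reagents that add atoms: sodium chlorite, [Na+].[O-]Cl=O
Why: TEMPO-catalysed oxidation with chlorite as terminal oxidant at near-neutral pH takes a 2-arylethanol through the aldehyde to the acid without hydrolysing the ketal or chlorinating the electron-rich benzofuran.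

**Union and endgame (steps 16 to 22)**

Step 16
Reactants: 14 (1R)-3-iodo-2-(iodomethyl)-1-[3-methoxy-4-(triisopropylsilyloxy)phenyl]propan-1-ol; 26 benzofuran-2-ylacetic acid
Product: 27 (1R)-3-iodo-2-(iodomethyl)-1-[3-methoxy-4-(triisopropylsilyloxy)phenyl]propyl [6-(2-methyl-1,3-dioxolan-2-yl)-5-(triisopropylsilyloxy)-1-benzofuran-2-yl]acetate
Conditions: DCC, DMAP (cat.), CH2Cl2, 0 °C to rt
Reagents that add atoms: none
Why: Steglich esterification joins the fragments at the acyl carbon, so the C2–O bond is never broken and the R configuration is kept, and the nearly neutral medium leaves primary iodides, ketal and silyl ethers intact.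

Step 17
Reactants: 27 bis(iodomethyl) carbinyl benzofuran-2-ylacetate
Product: 29 trans δ-lactone (5R,6R)-5-(iodomethyl)-6-[3-methoxy-4-(triisopropylsilyloxy)phenyl]-3-[6-(2-methyl-1,3-dioxolan-2-yl)-5-(triisopropylsilyloxy)-1-benzofuran-2-yl]oxan-2-one (epimers at the benzofuranyl-bearing carbon C5 of the target numbering), via lithium enolate 28 (not isolated)
Conditions: LiN(SiMe3)2 (1.05 equiv), THF (0.01 M), −78 to 0 °C
Reagents that add atoms: none
Why: LiN(SiMe3)2 removes a proton from the CH2 group flanked by the ester carbonyl and benzofuran C2, and the carbon of lithium enolate 28 displaces iodide from one CH2I group in an intramolecular SN2 reaction that forms C4–C5. The closest known reaction type is the intramolecular alkylation of ester enolates to lactones, run here as a diastereotopic-group-selective cyclisation. The ring O1–C2–C3–C4–C5–C6 closes in the 6-(enolendo)-exo-tet mode, which the ring-closure rules for enolates allow. C3 is controlled by the existing C2 centre: in the chair-like transition state the aryl group sits equatorial and the reacting arm is the one that leaves the idle CH2I group equatorial and anti to O1 instead of wedged between O1 and the aryl ring, which should give the trans lactone (C3 reads R here only because iodine outranks oxygen), while the C5 mixture does not matter because C5 becomes sp2 at step 20. Two selectivities are needed, one arm over the other and carbon over oxygen attack (the latter would give a six-membered cyclic ketene acetal); the first rests on this conformational bias, the second on the soft iodide leaving group, the delocalised carbanion and the tight lithium–oxygen contact in THF without polar cosolvent. High dilution suppresses intermolecular alkylation, and a single equivalent of base leaves nothing to deprotonate 29 again.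

Step 18
Reactants: 29 trans δ-lactone
Product: 30 (5R,6R)-5-(iodomethyl)-6-[3-methoxy-4-(triisopropylsilyloxy)phenyl]-3-[6-(2-methyl-1,3-dioxolan-2-yl)-5-(triisopropylsilyloxy)-1-benzofuran-2-yl]oxan-2-ol (lactol; anomers and C5 epimers)
Conditions: i-Bu2AlH (1.2 equiv), CH2Cl2, −78 °C; aq. potassium sodium tartrate
Reagents that add atoms: none
Why: Partial reduction of a lactone with i-Bu2AlH stops at the aluminium hemiacetal at −78 °C, and primary iodide, ketal and silyl ethers are inert under these conditions.

Step 19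
Reactants: 30 ketal lactol
Product: 31 1-{2-[(5R,6R)-2-hydroxy-5-(iodomethyl)-6-(3-methoxy-4-triisopropylsilyloxyphenyl)oxan-3-yl]-5-(triisopropylsilyloxy)-1-benzofuran-6-yl}ethanone (keto lactol)
Conditions: PPTS (cat.), THF–H2O, 40 °C
Reagents that add atoms: water, O
Why: Mild acid-catalysed ketal hydrolysis is placed here because no enol ether exists yet, and at this acidity the electron-rich aryl ketal should ionise far faster than the benzylic C2–O bond, so C2 is not put at risk.

Step 20
Reactants: 31 keto lactol
Product: 33 1-{2-[(2R,3R)-3-(iodomethyl)-2-(3-methoxy-4-triisopropylsilyloxyphenyl)-3,4-dihydro-2H-pyran-5-yl]-5-(triisopropylsilyloxy)-1-benzofuran-6-yl}ethanone, via anomeric mesylate 32 (not isolated)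
Conditions: MsCl, Et3N, CH2Cl2, 0 °C to rt
Reagents that add atoms: none
Why: Lactol dehydration through the anomeric sulfonate, the method used to make glycals and dihydropyrans, proceeds by ionisation to the oxocarbenium ion and loss of the C5 proton, is driven by conjugation with the benzofuran, and lets all anomers and C5 epimers converge on one alkene.

Step 21
Reactants: 33 iodomethyl dihydropyran
Product: 34 [(2R,3S)-5-(6-acetyl-5-triisopropylsilyloxy-1-benzofuran-2-yl)-2-(3-methoxy-4-triisopropylsilyloxyphenyl)-3,4-dihydro-2H-pyran-3-yl]methyl acetate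
Conditions: CsOAc, dry DMF, 50 °C
Reagents that add atoms: caesium acetate, [Cs+].CC(=O)[O-]
Why: SN2 displacement of a primary iodide by CsOAc in a dipolar aprotic solvent, in which acetate is too weak a base for elimination, C3 is not a reacting centre (its descriptor changes to S only because oxygen replaces iodine), and dry conditions together with the bulky silyl groups guard the phenol ethers.

Step 22
Reactants: 34 bis-silyl ether of the target
Product: 35 propolis-benzofuran A, [(2R,3S)-5-(6-acetyl-5-hydroxy-1-benzofuran-2-yl)-2-(4-hydroxy-3-methoxyphenyl)-3,4-dihydro-2H-pyran-3-yl]methyl acetate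
Conditions: Bu4NF, AcOH (equimolar), THF, 0 °C
Reagents that add atoms: none
Why: Fluoride-induced cleavage of both aryl silyl ethers, buffered with acetic acid so that no free phenoxide can attack the acetate or open the C2–O1 bond through a quinone methide.

**Compound list**

1 | vanillin | COc1cc(C=O)ccc1O | starting material
2 | 3-methoxy-4-(triisopropylsilyloxy)benzaldehyde | COc1cc(C=O)ccc1O[Si](C(C)C)(C(C)C)C(C)C | intermediate
3 | (R)-4-benzyl-1,3-oxazolidin-2-one | O=C1OC[C@@H](Cc2ccccc2)N1 | starting material
4 | (E)-but-2-enoyl chloride | C/C=C/C(=O)Cl | starting material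
5 | N-lithio-(R)-4-benzyl-1,3-oxazolidin-2-one | [Li]N1[C@H](Cc2ccccc2)COC1=O | intermediate
6 | (R)-4-benzyl-3-[(E)-but-2-enoyl]-1,3-oxazolidin-2-one | C/C=C/C(=O)N1[C@H](Cc2ccccc2)COC1=O | intermediate
7 | (Z)-dibutylboron dienolate of 6 | C=C/C=C(\OB(CCCC)CCCC)N1[C@H](Cc2ccccc2)COC1=O | intermediate
8 | dibutylboron aldolate of 9 | COc1cc([C@H](OB(CCCC)CCCC)[C@@H](C=C)C(=O)N2[C@H](Cc3ccccc3)COC2=O)ccc1O[Si](C(C)C)(C(C)C)C(C)C | intermediate
9 | syn aldol adduct, (4R) auxiliary, (2R) α-carbon, (R) carbinol | COc1cc([C@H](O)[C@@H](C=C)C(=O)N2[C@H](Cc3ccccc3)COC2=O)ccc1O[Si](C(C)C)(C(C)C)C(C)C | intermediate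
10 | (1R,2S)-2-ethenyl-1-[3-methoxy-4-(triisopropylsilyloxy)phenyl]propane-1,3-diol | COc1cc([C@H](O)[C@@H](C=C)CO)ccc1O[Si](C(C)C)(C(C)C)C(C)C | intermediate
11 | secondary ozonide (1,2,4-trioxolane) of 10 | COc1cc([C@H](O)[C@@H](C2OCOO2)CO)ccc1O[Si](C(C)C)(C(C)C)C(C)C | intermediate
12 | (1R)-2-(hydroxymethyl)-1-[3-methoxy-4-(triisopropylsilyloxy)phenyl]propane-1,3-diol | COc1cc([C@H](O)C(CO)CO)ccc1O[Si](C(C)C)(C(C)C)C(C)C | intermediate
13 | (R)-carbinol bis-tosylate | COc1cc([C@H](O)C(COS(=O)(=O)c2ccc(C)cc2)COS(=O)(=O)c2ccc(C)cc2)ccc1O[Si](C(C)C)(C(C)C)C(C)C | intermediate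
14 | (1R)-3-iodo-2-(iodomethyl)-1-[3-methoxy-4-(triisopropylsilyloxy)phenyl]propan-1-ol | COc1cc([C@H](O)C(CI)CI)ccc1O[Si](C(C)C)(C(C)C)C(C)C | intermediate
15 | 2-bromo-1,4-dimethoxybenzene | COc1ccc(OC)c(Br)c1 | starting material
16 | 1-(4-bromo-2,5-dimethoxyphenyl)ethanone | COc1cc(C(C)=O)c(OC)cc1Br | intermediate
17 | 1-(4-bromo-2,5-dihydroxyphenyl)ethanone | CC(=O)c1cc(O)c(Br)cc1O | intermediate
18 | but-3-yn-1-ol | C#CCCO | starting material
19 | but-3-yn-1-yl acetate | C#CCCOC(C)=O | intermediate
20 | 4-(4-acetyl-2,5-dihydroxyphenyl)but-3-yn-1-yl acetate | CC(=O)OCCC#Cc1cc(O)c(C(C)=O)cc1O | intermediate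
21 | 2-(6-acetyl-5-hydroxy-1-benzofuran-2-yl)ethyl acetate | CC(=O)OCCc1cc2cc(O)c(C(C)=O)cc2o1 | intermediate
22 | 2-[6-acetyl-5-(triisopropylsilyloxy)-1-benzofuran-2-yl]ethyl acetate | CC(=O)OCCc1cc2cc(O[Si](C(C)C)(C(C)C)C(C)C)c(C(C)=O)cc2o1 | intermediate
23 | 2-[6-(2-methyl-1,3-dioxolan-2-yl)-5-(triisopropylsilyloxy)-1-benzofuran-2-yl]ethyl acetate | CC(=O)OCCc1cc2cc(O[Si](C(C)C)(C(C)C)C(C)C)c(C3(C)OCCO3)cc2o1 | intermediate
24 | 2-[6-(2-methyl-1,3-dioxolan-2-yl)-5-(triisopropylsilyloxy)-1-benzofuran-2-yl]ethanol | OCCc1cc2cc(O[Si](C(C)C)(C(C)C)C(C)C)c(C3(C)OCCO3)cc2o1 | intermediate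
25 | [6-(2-methyl-1,3-dioxolan-2-yl)-5-(triisopropylsilyloxy)-1-benzofuran-2-yl]acetaldehyde | O=CCc1cc2cc(O[Si](C(C)C)(C(C)C)C(C)C)c(C3(C)OCCO3)cc2o1 | intermediate
26 | [6-(2-methyl-1,3-dioxolan-2-yl)-5-(triisopropylsilyloxy)-1-benzofuran-2-yl]acetic acid | OC(=O)Cc1cc2cc(O[Si](C(C)C)(C(C)C)C(C)C)c(C3(C)OCCO3)cc2o1 | intermediate
27 | (1R)-bis(iodomethyl) carbinyl benzofuran-2-ylacetate (key-step precursor) | COc1cc([C@H](OC(=O)Cc2cc3cc(O[Si](C(C)C)(C(C)C)C(C)C)c(C4(C)OCCO4)cc3o2)C(CI)CI)ccc1O[Si](C(C)C)(C(C)C)C(C)C | intermediate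
28 | lithium enolate of 27 | COc1cc([C@H](OC(O[Li])=Cc2cc3cc(O[Si](C(C)C)(C(C)C)C(C)C)c(C4(C)OCCO4)cc3o2)C(CI)CI)ccc1O[Si](C(C)C)(C(C)C)C(C)C | intermediate
29 | trans δ-lactone with residual iodomethyl group, C2 R, C3 R, mixed at C5 (key-step product) | COc1cc([C@@H]2OC(=O)C(c3cc4cc(O[Si](C(C)C)(C(C)C)C(C)C)c(C5(C)OCCO5)cc4o3)C[C@H]2CI)ccc1O[Si](C(C)C)(C(C)C)C(C)C | intermediate
30 | ketal lactol, C2 R, C3 R | COc1cc([C@@H]2OC(O)C(c3cc4cc(O[Si](C(C)C)(C(C)C)C(C)C)c(C5(C)OCCO5)cc4o3)C[C@H]2CI)ccc1O[Si](C(C)C)(C(C)C)C(C)C | intermediate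
31 | keto lactol, C2 R, C3 R | COc1cc([C@@H]2OC(O)C(c3cc4cc(O[Si](C(C)C)(C(C)C)C(C)C)c(C(C)=O)cc4o3)C[C@H]2CI)ccc1O[Si](C(C)C)(C(C)C)C(C)C | intermediate
32 | anomeric mesylate of 31 | COc1cc([C@@H]2OC(OS(C)(=O)=O)C(c3cc4cc(O[Si](C(C)C)(C(C)C)C(C)C)c(C(C)=O)cc4o3)C[C@H]2CI)ccc1O[Si](C(C)C)(C(C)C)C(C)C | intermediate
33 | (2R,3R)-iodomethyl dihydropyran | COc1cc([C@@H]2OC=C(c3cc4cc(O[Si](C(C)C)(C(C)C)C(C)C)c(C(C)=O)cc4o3)C[C@H]2CI)ccc1O[Si](C(C)C)(C(C)C)C(C)C | intermediate
34 | (2R,3S)-bis(triisopropylsilyl) ether of the target | COc1cc([C@@H]2OC=C(c3cc4cc(O[Si](C(C)C)(C(C)C)C(C)C)c(C(C)=O)cc4o3)C[C@H]2COC(C)=O)ccc1O[Si](C(C)C)(C(C)C)C(C)C | intermediate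
35 | propolis-benzofuran A, (2R,3S) | COc1cc([C@@H]2OC=C(c3cc4cc(O)c(C(C)=O)cc4o3)C[C@H]2COC(C)=O)ccc1O | target

**Step count**

Total step count: 22 steps.
Longest linear sequence: 14 steps, from 15 to 35 through steps 8, 9 and 11 to 22.

**Steps most likely to fail**

Step 17. The enolate may close through oxygen instead of carbon, or it may discriminate poorly between the two arms. In that case the C4–C5 bond can be made between separate molecules and the ring closed afterwards by acyl substitution.
- The fallback sets out from 14 and 26.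
- Et3SiCl and imidazole convert 14 into the triethylsilyl ether F1, and Me3SiCHN2 converts 26 into the methyl ester F2.
- The lithium enolate of F2 (LiN(SiMe3)2, THF–DMPU, −78 to −20 °C) is alkylated with an excess of F1 to give the mono-alkylated iodo ester F3.
- HF·pyridine buffered with pyridine frees the carbinol to give the hydroxy ester F4, which lactonises on warming in toluene with 2-hydroxypyridine.
- No arm selection can be expected in this sequence, so the cis lactone F5 has to be removed by chromatography.
- The trans isomer comes back to the route at 29.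

Step 20. The lactol may react through its open hydroxy aldehyde form. The benzylic hydroxyl group would then be sulfonylated and C2 endangered by ionisation, and the amine may slowly quaternise the primary iodide. The lactol can be bypassed altogether.
- The fallback sets out from 29.
- KN(SiMe3)2 and diphenyl chlorophosphate (THF–DMPU, −78 °C) give the ketene acetal phosphate F6.
- Palladium-catalysed formate reduction (Pd(OAc)2, PPh3, HCO2H, Et3N) replaces the phosphate by hydrogen to give the ketal-protected enol ether F7.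
- PPTS in wet THF removes the ketal, which should hydrolyse much faster than the aryl-conjugated enol ether.
- The sequence comes back to the route at 33.

Step 11. Oxidative addition into the electron-rich bromophenoxide may be slow, the hydroquinone may be oxidised by adventitious air, and the alkyne may homocouple. Coupling and ring closure can then be separated.
- The fallback sets out from 17.
- Ac2O and pyridine give the diacetate F8, whose electron-poor ring should undergo a plain Sonogashira coupling with 19 to the aryl alkyne F9.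
- Ammonium acetate in aqueous methanol cleaves the two aryl acetates selectively and gives 20, now isolated.
- A separate cycloisomerisation (AuCl3 in MeCN, or Cs2CO3 in DMF) closes the furan ring.
- The sequence comes back to the route at 21.

**Further compounds**

F1 | step 17 | triethylsilyl ether of 14 | COc1cc([C@H](O[Si](CC)(CC)CC)C(CI)CI)ccc1O[Si](C(C)C)(C(C)C)C(C)C
F2 | step 17 | methyl ester of 26 | COC(=O)Cc1cc2cc(O[Si](C(C)C)(C(C)C)C(C)C)c(C3(C)OCCO3)cc2o1
F3 | step 17 | mono-alkylated iodo ester (C2 R, mixed at C3 and C5) | COc1cc([C@H](O[Si](CC)(CC)CC)C(CI)CC(C(=O)OC)c2cc3cc(O[Si](C(C)C)(C(C)C)C(C)C)c(C4(C)OCCO4)cc3o2)ccc1O[Si](C(C)C)(C(C)C)C(C)C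
F4 | step 17 | hydroxy ester (C2 R, mixed at C3 and C5) | COc1cc([C@H](O)C(CI)CC(C(=O)OC)c2cc3cc(O[Si](C(C)C)(C(C)C)C(C)C)c(C4(C)OCCO4)cc3o2)ccc1O[Si](C(C)C)(C(C)C)C(C)C
F5 | step 17 | cis lactone (C3 epimer of 29) | COc1cc([C@@H]2OC(=O)C(c3cc4cc(O[Si](C(C)C)(C(C)C)C(C)C)c(C5(C)OCCO5)cc4o3)C[C@@H]2CI)ccc1O[Si](C(C)C)(C(C)C)C(C)C
F6 | step 20 | ketene acetal diphenyl phosphate of 29 | COc1cc([C@@H]2OC(OP(=O)(Oc3ccccc3)Oc3ccccc3)=C(c3cc4cc(O[Si](C(C)C)(C(C)C)C(C)C)c(C5(C)OCCO5)cc4o3)C[C@H]2CI)ccc1O[Si](C(C)C)(C(C)C)C(C)C
F7 | step 20 | ketal-protected (2R,3R)-iodomethyl dihydropyran | COc1cc([C@@H]2OC=C(c3cc4cc(O[Si](C(C)C)(C(C)C)C(C)C)c(C5(C)OCCO5)cc4o3)C[C@H]2CI)ccc1O[Si](C(C)C)(C(C)C)C(C)C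
F8 | step 11 | 2-acetyl-5-bromobenzene-1,4-diyl diacetate | CC(=O)Oc1cc(C(C)=O)c(OC(C)=O)cc1Br
F9 | step 11 | 4-(2,5-diacetoxy-4-acetylphenyl)but-3-yn-1-yl acetate | CC(=O)OCCC#Cc1cc(OC(C)=O)c(C(C)=O)cc1OC(C)=O
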